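**Retrosynthetic overview**

1. Target 16 ⇐ tris-silyl ether 15 by one buffered fluoride step; rings A and B are bought as arenes, the oxirane is made early and ring C is made last.
2. Ring C, bond C2–C3: 15 ⇐ diazoketone 14 by diastereoselective rhodium-carbene 1,6-C–H insertion. Enabling feature: the O1–CH2 methylene (future C2) is α to O1 and benzylic to the electron-rich ring B, and ring A holds it ortho to the acyl carbon C4, so its C–H bonds are the only ones a carbene at C3 can reach through a six-membered transition state (both 1,5-atoms are hydrogen-free oxygens; the C6 prenyl group is meta and out of reach).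
3. 14 ⇐ methyl ketone 12 (detrifluoroacetylative diazo transfer) ⇐ phenol 6 + benzylic alcohol 11 (Mitsunobu ether bond O1–CH2).
4. 6 ⇐ phloroacetophenone 1 by bis-silylation, O-prenylation and para-Claisen–Cope rearrangement, which places the prenyl group at the future C6 without regioisomers.
5. 11 ⇐ methyl 4-hydroxy-3-iodobenzoate 7 by silylation, Stille prenylation, Shi epoxidation (oxirane ring and its stereocentre) and ester reduction.

Key step: step 11

Abbreviations: TBSO = tert-butyldimethylsilyloxy, TIPSO = triisopropylsilyloxy.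

Assumption: the enantiomer of Rh2(PTTL)4 (dirhodium tetrakis[N-phthaloyl-tert-leucinate]) in step 11 is taken to be the one that favours the 2S product; the sense of induction is to be confirmed on the first run.

**Route**

Step 1
Reactants: 1 1-(2,4,6-trihydroxyphenyl)ethanone (dried monohydrate)
Product: 2 1-[2,4-bis(TBSO)-6-hydroxyphenyl]ethanone
Conditions: TBSCl (2.1 equiv), imidazole, DMF, 0 °C to rt
Reagents that add atoms: tert-butyldimethylsilyl chloride, CC(C)(C)[Si](C)(C)Cl
Why: Silylation should take the para hydroxyl and one of the two equivalent ortho hydroxyls, while the second ortho hydroxyl stays free because it is locked in a hydrogen bond to the acetyl oxygen.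

Step 2
Reactants: 2 1-[2,4-bis(TBSO)-6-hydroxyphenyl]ethanone
Product: 3 1-[2,4-bis(TBSO)-6-(3-methylbut-2-enyloxy)phenyl]ethanone
Conditions: 3-methylbut-2-en-1-ol, PPh3, DIAD, THF, 0 °C to rt
Reagents that add atoms: 3-methylbut-2-en-1-ol, CC(C)=CCO
Why: Mitsunobu etherification should O-alkylate the acidic, chelated phenol under neutral conditions that spare the aryl silyl ethers and give no C-alkylation.

Step 3
Reactants: 3 1-[2,4-bis(TBSO)-6-(3-methylbut-2-enyloxy)phenyl]ethanone
Product: 6 1-[2,4-bis(TBSO)-6-hydroxy-3-(3-methylbut-2-enyl)phenyl]ethanone, via ortho-dienone 4 (not isolated), via para-dienone 5 (not isolated)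
Conditions: PhNEt2, 190 °C, sealed tube
Reagents that add atoms: none
Why: Aromatic Claisen rearrangement to the free ortho carbon gives dienone 4, whose crowded 1,1-dimethylallyl group should move on by Cope rearrangement to the para carbon (dienone 5) and tautomerise, so that the prenyl group ends between the two silyloxy groups and para to the regenerated hydroxyl (para-Claisen–Cope sequence with precedent on the corresponding bis(methoxymethyl) ether).

Step 4
Reactants: 7 methyl 4-hydroxy-3-iodobenzoate
Product: 8 methyl 3-iodo-4-(TIPSO)benzoate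
Conditions: TIPSCl, imidazole, DMF, rt
Reagents that add atoms: triisopropylsilyl chloride, CC(C)[Si](Cl)(C(C)C)C(C)C
Why: Standard phenol silylation; the bulky triisopropylsilyl ether is chosen to survive the basic epoxidation medium of step 6 and to be removable with fluoride at the end.

Step 5
Reactants: 8 methyl 3-iodo-4-(TIPSO)benzoate
Product: 9 methyl 3-(3-methylbut-2-enyl)-4-(TIPSO)benzoate
Conditions: Bu3SnCH2CH=CMe2, Pd(PPh3)4 (5 mol %), DMF, 90 °C
Reagents that add atoms: tributyl(3-methylbut-2-enyl)stannane, CCCC[Sn](CCCC)(CCCC)CC=C(C)C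
Why: Stille coupling of the aryl iodide, in which reductive elimination at the unsubstituted terminus of the prenylpalladium intermediate should give the linear prenyl arene while ester and silyl ether stay inert.

Step 6
Reactants: 9 methyl 3-(3-methylbut-2-enyl)-4-(TIPSO)benzoate
Product: 10 methyl 3-{[(2R)-3,3-dimethyloxiran-2-yl]methyl}-4-(TIPSO)benzoate
Conditions: D-fructose-derived Shi ketone (0.3 equiv), Oxone (2KHSO5·KHSO4·K2SO4), K2CO3, Bu4NHSO4, aq. Na2B4O7/Na2EDTA buffer, MeCN–CH2(OMe)2, 0 °C
Reagents that add atoms: potassium peroxymonosulfate (active component of Oxone), [K+].[O-]S(=O)(=O)OO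
Why: Shi asymmetric epoxidation, in which the chiral dioxirane transfers oxygen through a spiro transition state to one face of the trisubstituted olefin, is expected to set the (R)-configured oxirane carbon (the face this ketone selects for trans- and trisubstituted olefins).

Step 7
Reactants: 10 methyl 3-{[(2R)-3,3-dimethyloxiran-2-yl]methyl}-4-(TIPSO)benzoate
Product: 11 [3-{[(2R)-3,3-dimethyloxiran-2-yl]methyl}-4-(TIPSO)phenyl]methanol
Conditions: i-Bu2AlH (2.5 equiv), CH2Cl2, −78 °C; aq. Rochelle salt
Reagents that add atoms: none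
Why: Hydride reduction of the ester to the benzylic alcohol at −78 °C should be much faster than opening of the hindered trisubstituted oxirane, and the silyl ether is inert.

Step 8
Reactants: 6 1-[2,4-bis(TBSO)-6-hydroxy-3-(3-methylbut-2-enyl)phenyl]ethanone; 11 [3-{[(2R)-3,3-dimethyloxiran-2-yl]methyl}-4-(TIPSO)phenyl]methanol
Product: 12 1-[2,4-bis(TBSO)-6-{[3-{[(2R)-3,3-dimethyloxiran-2-yl]methyl}-4-(TIPSO)phenyl]methoxy}-3-(3-methylbut-2-enyl)phenyl]ethanone
Conditions: PPh3, DIAD, THF, 0 °C to rt
Reagents that add atoms: none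
Why: Mitsunobu etherification of the acidic ortho-acyl phenol with the primary benzylic alcohol should form the O1–CH2 bond under neutral conditions that the oxirane and all three silyl ethers tolerate.

Step 9
Reactants: 12 1-[2,4-bis(TBSO)-6-{[3-{[(2R)-3,3-dimethyloxiran-2-yl]methyl}-4-(TIPSO)phenyl]methoxy}-3-(3-methylbut-2-enyl)phenyl]ethanone
Product: 13 1-[2,4-bis(TBSO)-6-{[3-{[(2R)-3,3-dimethyloxiran-2-yl]methyl}-4-(TIPSO)phenyl]methoxy}-3-(3-methylbut-2-enyl)phenyl]-4,4,4-trifluorobutane-1,3-dione (used crude)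
Conditions: LiN(SiMe3)2 (1.1 equiv), THF, −78 °C; CF3CO2CH2CF3, −78 °C, 10 min; aq. NH4Cl
Reagents that add atoms: 2,2,2-trifluoroethyl trifluoroacetate, O=C(OCC(F)(F)F)C(F)(F)F
Why: Claisen-type C-acylation of the kinetic lithium enolate of the methyl ketone with a highly electrophilic trifluoroacetate should be fast enough at −78 °C to outrun silyl transfer from the ortho oxygen and activates the methyl group for diazo transfer.

Step 10
Reactants: 13 1-[2,4-bis(TBSO)-6-{[3-{[(2R)-3,3-dimethyloxiran-2-yl]methyl}-4-(TIPSO)phenyl]methoxy}-3-(3-methylbut-2-enyl)phenyl]-4,4,4-trifluorobutane-1,3-dione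
Product: 14 2-diazo-1-[2,4-bis(TBSO)-6-{[3-{[(2R)-3,3-dimethyloxiran-2-yl]methyl}-4-(TIPSO)phenyl]methoxy}-3-(3-methylbut-2-enyl)phenyl]ethanone
Conditions: p-ABSA, Et3N, H2O (1 equiv), MeCN, rt
Reagents that add atoms: 4-acetamidobenzenesulfonyl azide (p-ABSA), CC(=O)Nc1ccc(cc1)S(=O)(=O)N=[N+]=[N-]
Why: Regitz-type diazo transfer to the activated methylene followed by loss of the trifluoroacetyl group as the N-sulfonyl trifluoroacetamide (detrifluoroacetylative diazo transfer) should give the terminal diazoketone under mild base that spares oxirane and silyl ethers.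

Step 11
Reactants: 14 2-diazo-1-[2,4-bis(TBSO)-6-{[3-{[(2R)-3,3-dimethyloxiran-2-yl]methyl}-4-(TIPSO)phenyl]methoxy}-3-(3-methylbut-2-enyl)phenyl]ethanone
Product: 15 (2S)-5,7-bis(TBSO)-2-[3-{[(2R)-3,3-dimethyloxiran-2-yl]methyl}-4-(TIPSO)phenyl]-6-(3-methylbut-2-enyl)-2,3-dihydro-4H-chromen-4-one
Conditions: Rh2(PTTL)4 (1 mol %; enantiomer chosen for the 2S product), CH2Cl2, slow addition of 14, 0 °C
Reagents that add atoms: none
Why: Rh2(PTTL)4 should expel N2 from 14 to give an electrophilic rhodium-bound acylcarbene at the future C3, which inserts in a concerted, asynchronous three-centre step (hydride-like transfer, then C–C collapse) into one C–H bond of the O1–CH2–aryl methylene, forming the C2–C3 bond and returning the catalyst. The closest known reaction is the dirhodium-carboxylate-catalysed cyclisation of 2-alkoxyphenyl diazoketones to chroman-4-ones, which has also been run enantioselectively with chiral carboxylate ligands. Ring C closes by 1,6-C–H insertion through a six-membered chair-like transition state that contains O1; the more usual 1,5 mode is absent because both 1,5-atoms are ether oxygens without hydrogen. The C2 stereocentre is set under catalyst control, the chiral carboxylate pocket choosing between the two diastereotopic benzylic hydrogens, while the remote oxirane centre plays no part. The step needs insertion to beat oxonium-ylide formation at O1 (and the [1,2]-benzyl shift that would follow), attack on the 5-silyloxy oxygen and olefin cyclopropanation; this should be secured by the doubly activated C–H bond (α to O1 and benzylic to the p-silyloxyphenyl ring), the low nucleophilicity of aryl ether and aryl silyl ether oxygens toward a carboxylate-ligated rhodium carbene, the absence of C–H bonds α to the silyloxy oxygen, the meta placement of the C6 prenyl group (which cannot reach C3) and slow addition at high dilution.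

Step 12
Reactants: 15 (2S)-5,7-bis(TBSO)-2-[3-{[(2R)-3,3-dimethyloxiran-2-yl]methyl}-4-(TIPSO)phenyl]-6-(3-methylbut-2-enyl)-2,3-dihydro-4H-chromen-4-one
Product: 16 (2S)-2-[3-{[(2R)-3,3-dimethyloxiran-2-yl]methyl}-4-hydroxyphenyl]-5,7-dihydroxy-6-(3-methylbut-2-enyl)-2,3-dihydro-4H-chromen-4-one
Conditions: Bu4NF, AcOH (1:1, 3.3 equiv each), THF, 0 °C
Reagents that add atoms: none
Why: Fluoride should cleave all three aryl silicon–oxygen bonds while acetic acid keeps the liberated oxygens as phenols and not phenoxides, which avoids opening of the oxirane by the neighbouring 4'-oxygen and base-induced ring opening of the flavanone that would scramble C2.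

**Compound list**

1 | 1-(2,4,6-trihydroxyphenyl)ethanone (phloroacetophenone) | CC(=O)c1c(O)cc(O)cc1O | starting material
2 | 1-[2,4-bis(tert-butyldimethylsilyloxy)-6-hydroxyphenyl]ethanone | CC(=O)c1c(O)cc(O[Si](C)(C)C(C)(C)C)cc1O[Si](C)(C)C(C)(C)C | intermediate
3 | 1-[2,4-bis(tert-butyldimethylsilyloxy)-6-(3-methylbut-2-enyloxy)phenyl]ethanone | CC(=O)c1c(OCC=C(C)C)cc(O[Si](C)(C)C(C)(C)C)cc1O[Si](C)(C)C(C)(C)C | intermediate
4 | ortho-dienone: 2-acetyl-3,5-bis(tert-butyldimethylsilyloxy)-6-(2-methylbut-3-en-2-yl)cyclohexa-2,4-dien-1-one | CC(=O)C1=C(O[Si](C)(C)C(C)(C)C)C=C(O[Si](C)(C)C(C)(C)C)C(C(C)(C)C=C)C1=O | intermediate (not isolated)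
5 | para-dienone: 2-acetyl-3,5-bis(tert-butyldimethylsilyloxy)-4-(3-methylbut-2-enyl)cyclohexa-2,5-dien-1-one | CC(=O)C1=C(O[Si](C)(C)C(C)(C)C)C(CC=C(C)C)C(O[Si](C)(C)C(C)(C)C)=CC1=O | intermediate (not isolated)
6 | 1-[2,4-bis(tert-butyldimethylsilyloxy)-6-hydroxy-3-(3-methylbut-2-enyl)phenyl]ethanone | CC(=O)c1c(O)cc(O[Si](C)(C)C(C)(C)C)c(CC=C(C)C)c1O[Si](C)(C)C(C)(C)C | intermediate
7 | methyl 4-hydroxy-3-iodobenzoate | COC(=O)c1ccc(O)c(I)c1 | starting material
8 | methyl 3-iodo-4-(triisopropylsilyloxy)benzoate | COC(=O)c1ccc(O[Si](C(C)C)(C(C)C)C(C)C)c(I)c1 | intermediate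
9 | methyl 3-(3-methylbut-2-enyl)-4-(triisopropylsilyloxy)benzoate | COC(=O)c1ccc(O[Si](C(C)C)(C(C)C)C(C)C)c(CC=C(C)C)c1 | intermediate
10 | methyl 3-{[(2R)-3,3-dimethyloxiran-2-yl]methyl}-4-(triisopropylsilyloxy)benzoate | COC(=O)c1ccc(O[Si](C(C)C)(C(C)C)C(C)C)c(C[C@H]2OC2(C)C)c1 | intermediate
11 | [3-{[(2R)-3,3-dimethyloxiran-2-yl]methyl}-4-(triisopropylsilyloxy)phenyl]methanol | OCc1ccc(O[Si](C(C)C)(C(C)C)C(C)C)c(C[C@H]2OC2(C)C)c1 | intermediate
12 | 1-[2,4-bis(tert-butyldimethylsilyloxy)-6-{[3-{[(2R)-3,3-dimethyloxiran-2-yl]methyl}-4-(triisopropylsilyloxy)phenyl]methoxy}-3-(3-methylbut-2-enyl)phenyl]ethanone | CC(=O)c1c(OCc2ccc(O[Si](C(C)C)(C(C)C)C(C)C)c(C[C@H]3OC3(C)C)c2)cc(O[Si](C)(C)C(C)(C)C)c(CC=C(C)C)c1O[Si](C)(C)C(C)(C)C | intermediate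
13 | 4,4,4-trifluoro-1-aryl-butane-1,3-dione (aryl as in 12) | O=C(CC(=O)C(F)(F)F)c1c(OCc2ccc(O[Si](C(C)C)(C(C)C)C(C)C)c(C[C@H]3OC3(C)C)c2)cc(O[Si](C)(C)C(C)(C)C)c(CC=C(C)C)c1O[Si](C)(C)C(C)(C)C | intermediate
14 | 2-diazo-1-aryl-ethanone (aryl as in 12) | [N-]=[N+]=CC(=O)c1c(OCc2ccc(O[Si](C(C)C)(C(C)C)C(C)C)c(C[C@H]3OC3(C)C)c2)cc(O[Si](C)(C)C(C)(C)C)c(CC=C(C)C)c1O[Si](C)(C)C(C)(C)C | intermediate
15 | (2S)-5,7-bis(tert-butyldimethylsilyloxy)-2-[3-{[(2R)-3,3-dimethyloxiran-2-yl]methyl}-4-(triisopropylsilyloxy)phenyl]-6-(3-methylbut-2-enyl)-2,3-dihydro-4H-chromen-4-one | CC(C)=CCc1c(O[Si](C)(C)C(C)(C)C)cc2c(c1O[Si](C)(C)C(C)(C)C)C(=O)C[C@@H](c1ccc(O[Si](C(C)C)(C(C)C)C(C)C)c(C[C@H]3OC3(C)C)c1)O2 | intermediate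
16 | (2S)-2-[3-{[(2R)-3,3-dimethyloxiran-2-yl]methyl}-4-hydroxyphenyl]-5,7-dihydroxy-6-(3-methylbut-2-enyl)-2,3-dihydro-4H-chromen-4-one | CC(C)=CCc1c(O)cc2c(c1O)C(=O)C[C@@H](c1ccc(O)c(C[C@H]3OC3(C)C)c1)O2 | target

**Summary**

Total step count: 12. Longest linear sequence: 9 steps (7 → 8 → 9 → 10 → 11 → 12 → 13 → 14 → 15 → 16).

**Steps most likely to fail**

Step 11 (key step). The carbene may attack the lone pair of O1 and the resulting oxonium ylide may undergo a [1,2]-shift of the electron-rich benzyl group (ring contraction to a benzofuranone skeleton), or the catalyst may discriminate poorly between the two diastereotopic benzylic hydrogens. The fallback closes ring C at the O1–C2 bond by known chalcone chemistry and sets out from phenol 6 and alcohol 11. Alcohol 11 would be oxidised with MnO2 in CH2Cl2 to 3-{[(2R)-3,3-dimethyloxiran-2-yl]methyl}-4-(triisopropylsilyloxy)benzaldehyde F1. Claisen–Schmidt condensation of the dilithio derivative of 6 (LiN(SiMe3)2, THF, −78 °C to rt) with this aldehyde should give (2E)-1-[2,4-bis(tert-butyldimethylsilyloxy)-6-hydroxy-3-(3-methylbut-2-enyl)phenyl]-3-[3-{[(2R)-3,3-dimethyloxiran-2-yl]methyl}-4-(triisopropylsilyloxy)phenyl]prop-2-en-1-one F2. Diastereoselective intramolecular oxa-Michael addition of its single free phenol under a quinine- or quinidine-derived bifunctional thiourea catalyst (the pseudoenantiomer that leads to the 2S series) in toluene would then give 15, where the route is rejoined before step 12. If the selectivity is moderate, 15 would be enriched by crystallisation or preparative chiral chromatography.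

Step 3. The ortho-dienone may tautomerise before the Cope shift, which stops the sequence at the 1,1-dimethylallyl phenol, or silyl groups may be lost or migrate at 190 °C. The fallback replaces the sigmatropic relay by direct C-prenylation and steric differentiation of the two ortho hydroxyls, and sets out from 1. Prenyl bromide with DBU in THF should give 1-[2,4,6-trihydroxy-3-(3-methylbut-2-enyl)phenyl]ethanone F3 as the only mono-C-prenyl isomer, because the two free ring positions are equivalent. One equivalent of TBSCl with imidazole should silylate the para hydroxyl to give 1-[4-(tert-butyldimethylsilyloxy)-2,6-dihydroxy-3-(3-methylbut-2-enyl)phenyl]ethanone F4. Mitsunobu etherification with 11 should take the less hindered ortho hydroxyl (the one not flanked by the prenyl group) and give 1-[4-(tert-butyldimethylsilyloxy)-2-hydroxy-6-{[3-{[(2R)-3,3-dimethyloxiran-2-yl]methyl}-4-(triisopropylsilyloxy)phenyl]methoxy}-3-(3-methylbut-2-enyl)phenyl]ethanone F5. Silylation of the remaining chelated hydroxyl (TBSCl, imidazole, DMAP, DMF, 40 °C) would give 12, where the route is rejoined before step 9.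

Step 9. The silyl group may transfer from the ortho oxygen to the enolate oxygen (1,5 oxygen-to-oxygen migration) before acylation, or acylation of the hindered ketone enolate may stay incomplete. The fallback avoids any anionic enolate and sets out from 12. Condensation with N,N-dimethylformamide dimethyl acetal in toluene at 100 °C should give the enaminone (2E)-3-(dimethylamino)-1-aryl-prop-2-en-1-one (aryl as in 12) F6. Regitz-type diazo transfer with p-toluenesulfonyl azide in MeCN (cycloaddition to the enamine double bond, then cycloreversion with loss of the sulfonyl formamidine) would give diazoketone 14, where the route is rejoined before step 11; compound 13 is bypassed.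

**Further compounds**

F1 | step 11 | 3-{[(2R)-3,3-dimethyloxiran-2-yl]methyl}-4-(triisopropylsilyloxy)benzaldehyde | O=Cc1ccc(O[Si](C(C)C)(C(C)C)C(C)C)c(C[C@H]2OC2(C)C)c1
F2 | step 11 | (2E)-1-[2,4-bis(tert-butyldimethylsilyloxy)-6-hydroxy-3-(3-methylbut-2-enyl)phenyl]-3-[3-{[(2R)-3,3-dimethyloxiran-2-yl]methyl}-4-(triisopropylsilyloxy)phenyl]prop-2-en-1-one | O=C(/C=C/c1ccc(O[Si](C(C)C)(C(C)C)C(C)C)c(C[C@H]2OC2(C)C)c1)c1c(O)cc(O[Si](C)(C)C(C)(C)C)c(CC=C(C)C)c1O[Si](C)(C)C(C)(C)C
F3 | step 3 | 1-[2,4,6-trihydroxy-3-(3-methylbut-2-enyl)phenyl]ethanone | CC(=O)c1c(O)cc(O)c(CC=C(C)C)c1O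
F4 | step 3 | 1-[4-(tert-butyldimethylsilyloxy)-2,6-dihydroxy-3-(3-methylbut-2-enyl)phenyl]ethanone | CC(=O)c1c(O)cc(O[Si](C)(C)C(C)(C)C)c(CC=C(C)C)c1O
F5 | step 3 | 1-[4-(tert-butyldimethylsilyloxy)-2-hydroxy-6-{[3-{[(2R)-3,3-dimethyloxiran-2-yl]methyl}-4-(triisopropylsilyloxy)phenyl]methoxy}-3-(3-methylbut-2-enyl)phenyl]ethanone | CC(=O)c1c(OCc2ccc(O[Si](C(C)C)(C(C)C)C(C)C)c(C[C@H]3OC3(C)C)c2)cc(O[Si](C)(C)C(C)(C)C)c(CC=C(C)C)c1O
F6 | step 9 | (2E)-3-(dimethylamino)-1-[2,4-bis(tert-butyldimethylsilyloxy)-6-{[3-{[(2R)-3,3-dimethyloxiran-2-yl]methyl}-4-(triisopropylsilyloxy)phenyl]methoxy}-3-(3-methylbut-2-enyl)phenyl]prop-2-en-1-one | CN(C)/C=C/C(=O)c1c(OCc2ccc(O[Si](C(C)C)(C(C)C)C(C)C)c(C[C@H]3OC3(C)C)c2)cc(O[Si](C)(C)C(C)(C)C)c(CC=C(C)C)c1O[Si](C)(C)C(C)(C)C
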